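If Q and G exchange reversibly, the share of Q follows how far that exchange has gone, so the useful reckoning is the fraction of the way to balance still left, not the G made.

| setting | beta | gamma | theta | spring | summer | dusk | dawn |
|---|---|---|---|---|---|---|---|
| D | 0.10 M | 0.10 M | 0.10 M | 0.10 M | 0.10 M (fed, over 2.50 d) | 0.10 M | 0.10 M |
| L | 0.80 equiv | 0.54 equiv | 1.2 equiv | 0.800 equiv (fed, over 2.50 d) | 0.800 equiv | 0.800 equiv | 0.800 equiv |
| remark | run made earlier | run made earlier | run made earlier | a stirred flask in which L is dosed at a steady rate over 2.50 d without added volume, worked up at 5.0 d | a stirred flask in which D is dosed at a steady rate over 2.50 d without added volume, worked up at 5.0 d | a single well-mixed tank run continuously and read at steady state, 5.0 d in it on average | a closed flask charged with all of it at once and left for 5.0 d |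
| time |  |  |  | 5.0 d | 5.0 d |  | 5.0 d |

| run | time / d | Q / % | G / % | D / % |
|---|---|---|---|---|
| beta | 0.333 | 61 | 1 | 26 |
| beta | 1.04 | 85 | 14 | 3 |
| beta | 1.67 | 78 | 20 | 1 |
| beta | 2.50 | 71 | 26 | 0 |
| beta | 4.00 | 67 | 35 | 2 |
| beta | 5.00 | 62 | 34 | 0 |
| gamma | 0.250 | 54 | 3 | 39 |
| gamma | 0.833 | 79 | 12 | 8 |
| gamma | 1.25 | 82 | 17 | 1 |
| gamma | 2.00 | 75 | 20 | 0 |
| gamma | 3.00 | 72 | 29 | 0 |
| gamma | 4.00 | 63 | 31 | 1 |
| theta | 0.333 | 65 | 4 | 25 |
| theta | 0.500 | 75 | 5 | 14 |
| theta | 0.833 | 82 | 8 | 4 |
| theta | 1.67 | 74 | 18 | 0 |
| theta | 2.50 | 72 | 26 | 3 |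
| theta | 4.00 | 66 | 35 | 4 |

(standard deviation of a reading: 2 percentage points)

* the set-up with the highest share of Q in all that became Q or G, at the outlet or at the end ("none" if the first two lie within 2 percentage points) (spring / summer / dusk / dawn / none)
* share of Q in all that became Q or G, at the outlet or at the end, spring
* share of Q in all that became Q or G, at the outlet or at the end, summer
* share of Q in all that became Q or G, at the outlet or at the end, dusk
* share of Q in all that became Q or G, at the outlet or at the end, dawn

- the stated concentrations are those of everything mixed, before any reaction; amounts are the same in each set-up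
- steps under discussion: D -> Q; D + L -> E; L + E <-> Z; Q <-> G
- the feed brings no volume worth counting
- the earlier runs were made in a closed, stirred flask

In the beta run, D stands at 26% after 0.333 d; the theta run, richer in L, stands at 25%, a difference inside the scatter of 2 percentage points. This reading shows no part for L in the loss of D. D's own time in the beta run, 0.247 d, is shorter than the 5.0 d in the vessel, so two times remain: the relaxation time of Q and G, and the time in the vessel. Summer's dosing of D over 2.50 d shortens the second time: its last portion spends 2.50 d in the flask, against 5.0 d for its first.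

In the beta run, the readings of the gap between Q and G give a slope from 1.04 d to 2.50 d that is 2.05 times the slope from there to 4.00 d. My reading is therefore a relaxation rate of 0.487 d⁻¹, a time of 2.06 d. The relaxation number, time in the vessel over relaxation time, is 2.43. This is kinetic against thermodynamic control in one figure. A closed flask keeps exp(−number) of the way, 0.0878. A mixed tank, with its spread of ages, keeps one over one plus the number, 0.291, which is more. So I expect dusk to lead.

The forecast also names dusk: 72.3% for dusk, 68.8% for summer, 64.8% for spring and 64.8% for dawn, holding that “L therefore appears irrelevant, and dosing it changes nothing”.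

The flasks give dusk as best: dusk 72.9%, summer 68.8%, spring 66.1%, dawn 66.1%.

    D → Q (k = 0.150 h⁻¹)
    D + L → E (k = 0.0440 M⁻¹ h⁻¹)
    L + E ⇌ Z (K = 78.0 M⁻¹, k = 0.0360 M⁻¹ h⁻¹)
    Q ⇌ G (K = 0.560, k = 0.00920 h⁻¹)

The relaxation half-life of Q and G in dawn, 1.13 d, is shorter than the 5.0 d in the vessel, which makes the relaxation number 3.08 and leaves 0.0460 of the way in dawn against 0.245 in dusk. The same flask as dawn read at 3.0 d has the number 1.85, leaves 0.157 of the way, and holds a share of Q above that of dawn, at 70.9%.

The readings are simulated with constants of no real substance, noise included.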